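Substrate is conserved, so whatever is not target in amber, the flask asked about, still stands somewhere. I call u the missing share: one minus target, as a fraction of the charge.

| setting | amber | ochre | flask |
|---|---|---|---|
| solid substrate | 0.10 M | 0.10 M | 0.10 M |
| partner | 0.12 M | 0.18 M | 0.120 M |
| protic impurity | 0.020 M | 0.020 M | 0.0200 M |
| temperature | 20 °C | 15 °C | 20 °C |
| remark | the very flask that is asked about, followed so far | run made earlier |  |
| time |  |  | 30 min |

| run | time / min | target / % | solid substrate / % |
|---|---|---|---|
| amber | 2.50 | 74.6 | 0.1 |
| amber | 6.00 | 65.1 | 0 |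
| amber | 12.0 | 53.2 | 0 |
| amber | 20.0 | 41.4 | 0.1 |
| ochre | 1.50 | 93.2 | 0.2 |
| ochre | 4.00 | 92.2 | 0 |
| ochre | 8.00 | 89.2 | 0.1 |
| ochre | 12.0 | 83.8 | 0.8 |

(scatter of a reading: 0.5 percentage points)

- epsilon: at 30 min raise the temperature by 15 K, then wait 15 min
- zeta: at 30 min add partner, 100% of the amount charged, then wait 15 min
- gamma: change nothing and wait 15 min more

- additions leave the volume as it is
- at the start none of the solid substrate is in solution
- a reading or a percentage of target counts all its forms, free or not

* target, in percent of the solid substrate first charged, at 30 min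
* the option that brings most further target ("none" if no option brings more than 2 percentage points) (epsilon / zeta / gamma / none)
* target present, in percent of the solid substrate first charged, after epsilon
* target present, in percent of the solid substrate first charged, after gamma

In the amber table solid substrate reads 0% at 6.00 min, so I take u there as dissolved substrate, returned by a reversible step. Down the rows u runs 25.4%, 34.9%, 46.8%, 58.6%. The loss slows, but u squared climbs evenly between rows: 0.0164 min⁻¹, 0.0162 min⁻¹, 0.0155 min⁻¹. So I carry the square rate, the growth of u squared per minute from first reading to last, 0.0159 min⁻¹.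

The ochre table reads against this. With c(partner) at 0.18 M and the bath at 15 °C, ochre holds 92.2% at 4.00 min, more than amber's 65.1% at 6.00 min. I read that as more partner, the cooler bath or both keeping substrate in target.

Running the square rate forward, amber has u = 70.9% at 30 min, so target 29.1%. Gamma gives u = 86.1%, so target 13.9%. If 15 K triples the rate, a guess of mine, u squared reckons to 1.22, past one, so I reckon epsilon leaves about no target. I commit to zeta, adding 0.120 M of partner against 0.0709 M of missing substrate; that compares charges and says nothing of how long the partner lasts.

The forecast differs from me: 31.5% (28% to 34%), best none, epsilon 13%, gamma 22%, because partner “cannot create more once the substrate is consumed”.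

The flask gives 28.2%, best zeta.

    solid substrate ⇌ dissolved substrate, rate k1*(cs1 - [dissolved substrate]) while solid is left; crystals form when [dissolved substrate] > cs1 (solubility = 0.0730 M, k = 0.220 s⁻¹)
    solid product ⇌ target, rate k2*(cs2 - [target]) while solid is left; crystals form when [target] > cs2 (solubility = 8.00 mM, k = 0.390 s⁻¹)
    partner + protic impurity → quenched reagent (k = 0.330 L mol⁻¹ s⁻¹, Ea = 54.0 kJ mol⁻¹)
    dissolved substrate + partner ⇌ target (K = 23.0 L mol⁻¹, k = 0.740 L mol⁻¹ s⁻¹, Ea = 49.0 kJ mol⁻¹, ΔH = −28.0 kJ mol⁻¹)
    partner → decomposed reagent (k = 0.00460 s⁻¹, Ea = 89.0 kJ mol⁻¹)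
    (constants at 20 °C)

Zeta brings 35 percentage points, epsilon leaves 0% and gamma 10.1%. At 30.0 min the flask holds dissolved substrate 71.8% beside target 28.2%. From 28.2% to 10.1% u squared grows 0.0195 min⁻¹, faster than the amber 0.0159 min⁻¹. In the neighbour charged with 0.040 M of solid substrate, the same molar square rate reckons u squared to 2.99 by 30 min, past one. That neighbour holds 1.77% target.

All runs are calculated on assumed constants; scatter was added.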